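**Retrosynthetic overview**
- Numbering (icetexane): ring A = C1–C5 and C10; seven-membered ring B = C5, C6, C7, C8, C9, C20, C10; ring C = C8, C9, C11–C14; C19 = lactone carbonyl on C4, joined through O to C6.
- Ring C hydroxyquinone comes last, by oxidation of a 12,14-resorcinol; the C1 carbinol comes from 1,2-reduction of a ring A enone.
- Key disconnection: the lactone C6–O bond, formed by anti addition of the C19 carboxylate to a terminal alkyne activated by an aryl-palladium species (this also makes C7–C8); ring B then closes by aldol condensation (C10=C20).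
- Ring A, with the C4 quaternary centre and a cis C5 alkyne, comes from an enantioselective Diels–Alder reaction of a 1-alkynyl-3-siloxydiene with methacrolein.
- Order of ring formation: A, then lactone, then B; ring C is carried in from a symmetric benzaldehyde and oxidised at the end.

Assumptions: aldehyde 9 (a tapinarof intermediate) is taken as purchasable; the (S)-oxazaborolidinium catalyst is assumed to give the (1S,2R) adduct 6, and its mirror-image catalyst is used if the opposite sense is found.

**Step 1**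
Reactants: 1 3-(trimethylsilyl)propynal; 2 1-(triphenylphosphoranylidene)propan-2-one
Product: 3 (E)-6-(trimethylsilyl)hex-3-en-5-yn-2-one
Conditions: CH2Cl2, rt
Reagents that add atoms: none
Why: Wittig olefination with a stabilised ylide is reliably (E)-selective on ynals and leaves the silyl alkyne untouched.

**Step 2**
Reactants: 3 (E)-6-(trimethylsilyl)hex-3-en-5-yn-2-one
Product: 4 (E)-triisopropyl{[6-(trimethylsilyl)hexa-1,3-dien-5-yn-2-yl]oxy}silane
Conditions: TIPSOTf, Et3N, Et2O, 0 °C
Reagents that add atoms: triisopropylsilyl triflate, CC(C)[Si](OS(=O)(=O)C(F)(F)F)(C(C)C)C(C)C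
Why: Soft enolisation (silyl triflate/amine) can only occur at the methyl group of this enone, giving the cross-conjugated 2-siloxydiene as a robust TIPS enol ether.

**Step 3**
Reactants: 4 (E)-triisopropyl{[6-(trimethylsilyl)hexa-1,3-dien-5-yn-2-yl]oxy}silane; 5 methacrolein
Product: 7 (1S,2S)-2-ethynyl-1-methyl-4-oxocyclohexane-1-carbaldehyde, via bis-silylated cycloadduct 6 (not isolated)
Conditions: (S)-o-tolyl-CBS oxazaborolidine (20 mol%), Tf2NH (18 mol%), CH2Cl2, −78 °C; then Bu4NF, AcOH, THF, 0 °C
Reagents that add atoms: none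
Why: Enantioselective Diels–Alder reaction under chiral oxazaborolidinium Lewis acid catalysis, in which the siloxy group (para) and the alkynyl terminus (ortho) direct the same regiochemistry, the endo transition state places alkyne and formyl group cis (C5 relative to C4), and the catalyst shields one face of bound methacrolein to set the C4 quaternary centre; buffered fluoride then removes both silyl groups.

**Step 4**
Reactants: 7 (1S,2S)-2-ethynyl-1-methyl-4-oxocyclohexane-1-carbaldehyde
Product: 8 (1S,2S)-2-ethynyl-1-methyl-4-oxocyclohexane-1-carboxylic acid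
Conditions: NaClO2, NaH2PO4, 2-methyl-2-butene, t-BuOH/H2O, rt
Reagents that add atoms: sodium chlorite, [Na+].[O-]Cl=O
Why: Pinnick oxidation converts the hindered, non-enolisable aldehyde to the acid without touching the ketone, the alkyne or either stereocentre.

**Step 5**
Reactants: 9 4-isopropyl-3,5-dimethoxybenzaldehyde
Product: 10 2-iodo-4-isopropyl-3,5-dimethoxybenzaldehyde
Conditions: NIS, CF3CO2H (cat.), MeCN, rt
Reagents that add atoms: N-iodosuccinimide, O=C1CCC(=O)N1I
Why: Electrophilic aromatic iodination; the two free ring positions are equivalent by symmetry and each is ortho/para to a methoxy group, so one equivalent of NIS gives a single mono-iodide.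

**Step 6**
Reactants: 8 (1S,2S)-2-ethynyl-1-methyl-4-oxocyclohexane-1-carboxylic acid; 10 2-iodo-4-isopropyl-3,5-dimethoxybenzaldehyde
Product: 12 (4S,5R)-12,14-dimethoxy-1-oxoicetexa-6,8,10(20),11,13-pentaen-19,6-olide, via arylidene enol lactone aldehyde 11 (not isolated)
Conditions: Pd(PPh3)4 (5 mol%), Et3N, DMSO, 50 °C; then K2CO3, 4 Å MS, 80 °C
Reagents that add atoms: none
Why: Proposed new method: zerovalent palladium inserts into the C–I bond of 10, the resulting aryl-palladium iodide (divalent palladium) π-activates the alkyne of the ammonium carboxylate of 8, the cis carboxylate attacks C6 5-exo-dig anti to palladium (the C6–O bond), and C–C reductive elimination gives the (E)-arylidene enol lactone 11 with the formyl group held over C10, so that carbonate-mediated enolisation, seven-membered aldol closure and E1cB dehydration form C10=C20 and ring B (only C10, not C2, can reach the aldehyde; sieves remove the water to protect the enol lactone; no new stereocentre, C5 stays cis-fused); the closest known reaction type is the intermolecular palladium-catalysed arylative lactonisation of 4-pentynoic acids with aryl halides, followed by a Claisen–Schmidt condensation, not previously merged into a (4+3) benzannulation.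

**Step 7**
Reactants: 12 (4S,5R)-12,14-dimethoxy-1-oxoicetexa-6,8,10(20),11,13-pentaen-19,6-olide
Product: 13 (4S,5R)-12,14-dihydroxy-1-oxoicetexa-6,8,10(20),11,13-pentaen-19,6-olide
Conditions: BBr3, CH2Cl2, −78 to −20 °C; NaHCO3 aq. quench at −78 °C
Reagents that add atoms: none
Why: Lewis-acid aryl methyl ether cleavage is done at the ketone stage, before the acid-sensitive allylic alcohol exists, and the cold basic quench avoids acid-promoted attack of the C14 phenol on the enol lactone.

**Step 8**
Reactants: 13 (4S,5R)-12,14-dihydroxy-1-oxoicetexa-6,8,10(20),11,13-pentaen-19,6-olide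
Product: 14 (1R,4S,5R)-1,12,14-trihydroxyicetexa-6,8,10(20),11,13-pentaen-19,6-olide
Conditions: NaBH4, CeCl3·7H2O, MeOH/THF, −78 °C
Reagents that add atoms: none
Why: Luche 1,2-reduction of the exocyclic enone, with the small hydride expected to add axially from the convex face (the face carrying H5 and the C4 methyl) so that the new hydroxyl is equatorial and cis to the lactone (1R).

**Step 9**
Reactants: 14 (1R,4S,5R)-1,12,14-trihydroxyicetexa-6,8,10(20),11,13-pentaen-19,6-olide
Product: 15 target
Conditions: (KSO3)2NO (3 equiv), KH2PO4 buffer (pH 6), acetone/H2O, 0 °C to rt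
Reagents that add atoms: potassium nitrosodisulfonate, [K+].[K+].[O]N(S(=O)(=O)[O-])S(=O)(=O)[O-]
Why: Teuber oxidation of the resorcinol at its only free ring position (C11, para to the C14 hydroxyl) gives the 12-hydroxy-11,14-quinone directly under near-neutral conditions that spare the enol lactone, the allylic alcohol and all three stereocentres.

**Compound list**
1 | 3-(trimethylsilyl)propynal | C[Si](C)(C)C#CC=O | starting material
2 | 1-(triphenylphosphoranylidene)propan-2-one | CC(=O)C=P(c1ccccc1)(c1ccccc1)c1ccccc1 | starting material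
3 | (E)-6-(trimethylsilyl)hex-3-en-5-yn-2-one | CC(=O)/C=C/C#C[Si](C)(C)C | intermediate
4 | (E)-triisopropyl{[6-(trimethylsilyl)hexa-1,3-dien-5-yn-2-yl]oxy}silane | C=C(O[Si](C(C)C)(C(C)C)C(C)C)/C=C/C#C[Si](C)(C)C | intermediate
5 | methacrolein | CC(=C)C=O | starting material
6 | (1S,2R)-1-methyl-4-[(triisopropylsilyl)oxy]-2-[(trimethylsilyl)ethynyl]cyclohex-3-ene-1-carbaldehyde (alkyne cis to CHO; not isolated) | C[Si](C)(C)C#C[C@@H]1C=C(O[Si](C(C)C)(C(C)C)C(C)C)CC[C@]1(C)C=O | intermediate
7 | (1S,2S)-2-ethynyl-1-methyl-4-oxocyclohexane-1-carbaldehyde (ethynyl cis to CHO) | C#C[C@@H]1CC(=O)CC[C@]1(C)C=O | intermediate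
8 | (1S,2S)-2-ethynyl-1-methyl-4-oxocyclohexane-1-carboxylic acid (ethynyl cis to CO2H) | C#C[C@@H]1CC(=O)CC[C@]1(C)C(=O)O | intermediate
9 | 4-isopropyl-3,5-dimethoxybenzaldehyde | COc1cc(C=O)cc(OC)c1C(C)C | starting material
10 | 2-iodo-4-isopropyl-3,5-dimethoxybenzaldehyde | COc1cc(C=O)c(I)c(OC)c1C(C)C | intermediate
11 | 2-{(E)-[(3aR,7aS)-7a-methyl-1,5-dioxohexahydro-2-benzofuran-3(1H)-ylidene]methyl}-4-isopropyl-3,5-dimethoxybenzaldehyde (aryl trans to lactone O; not isolated) | O=Cc1cc(OC)c(C(C)C)c(OC)c1/C=C1/OC(=O)[C@@]2(C)CCC(=O)C[C@@H]12 | intermediate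
12 | (4S,5R)-12,14-dimethoxy-1-oxoicetexa-6,8,10(20),11,13-pentaen-19,6-olide (13-isopropyl; cis-fused lactone) | CC(C)c1c(OC)cc2c(c1OC)C=C1OC(=O)[C@@]3(C)CCC(=O)C(=C2)[C@@H]13 | intermediate
13 | (4S,5R)-12,14-dihydroxy-1-oxoicetexa-6,8,10(20),11,13-pentaen-19,6-olide | CC(C)c1c(O)cc2c(c1O)C=C1OC(=O)[C@@]3(C)CCC(=O)C(=C2)[C@@H]13 | intermediate
14 | (1R,4S,5R)-1,12,14-trihydroxyicetexa-6,8,10(20),11,13-pentaen-19,6-olide (1-OH cis to lactone) | CC(C)c1c(O)cc2c(c1O)C=C1OC(=O)[C@@]3(C)CC[C@@H](O)C(=C2)[C@@H]13 | intermediate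
15 | (1R,4S,5R)-1,12-dihydroxy-11,14-dioxoicetexa-6,8,10(20),12-tetraen-19,6-olide | CC(C)C1=C(O)C(=O)C2=C(C=C3OC(=O)[C@@]4(C)CC[C@@H](O)C(=C2)[C@@H]34)C1=O | target

**Totals**
Total steps: 9. Longest linear sequence: 8 (steps 1–4, then 6–9).

**Three steps most likely to fail**

Step 3 (enantio- and endo-selectivity on a diene class not yet tested with this catalyst). The fallback sets out from 4 and 5 and comes back at 8. Promote the cycloaddition with achiral Me2AlCl (CH2Cl2, −78 °C) to the racemic endo cycloadduct F1, and desilylate as in step 3 to the racemic cis keto aldehyde F2. Oxidise with NaClO2 to the racemic cis keto acid F3, then resolve by crystallising the 1-phenylethylammonium salt of the (1S,2S)-acid F4 (one amine enantiomer is used, whichever gives the better-crystallising salt with this acid). Acidification with aqueous HCl gives 8.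

Step 6 (the new annulation). The fallback uses known reactions, sets out from 8 and 10 and comes back at 12. Iodolactonise 8 (NIS, NaHCO3, MeCN; 5-exo-dig, anti addition) to the (E)-iodomethylene enol lactone F5. Convert 10 to the arylboronic pinacol ester F6 (B2pin2, Pd(dppf)Cl2, KOAc, dioxane). Suzuki coupling of F5 with F6 (Pd(PPh3)4, K3PO4, dioxane, 60 °C) retains the alkene geometry and gives 11, now isolated. A separate acid-catalysed aldol condensation (TsOH, toluene, 80 °C, 4 Å MS) closes ring B to 12.

Step 7 (BBr3 in the presence of the enol lactone and enone). The fallback sets out from 12 and comes back at 15. Reduce 12 first (NaBH4, CeCl3·7H2O) to the dimethoxy allylic alcohol F7. Oxidise the arene directly with (NH4)2Ce(NO3)6 (MeCN/H2O, 0 °C; oxidative demethylation at C14 and oxygenation of C11–H) to the 12-O-methyl quinone F8. Cleave the chelated vinylogous methyl ester with BCl3 (CH2Cl2, −78 °C) to give 15.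

**Further compounds**
F1 | step 3 | racemic endo cycloadduct, (1S,2R) and (1R,2S) forms of 1-methyl-4-[(triisopropylsilyl)oxy]-2-[(trimethylsilyl)ethynyl]cyclohex-3-ene-1-carbaldehyde | C[Si](C)(C)C#C[C@@H]1C=C(O[Si](C(C)C)(C(C)C)C(C)C)CC[C@]1(C)C=O.C[Si](C)(C)C#C[C@H]1C=C(O[Si](C(C)C)(C(C)C)C(C)C)CC[C@@]1(C)C=O
F2 | step 3 | racemic cis-2-ethynyl-1-methyl-4-oxocyclohexane-1-carbaldehyde | C#C[C@@H]1CC(=O)CC[C@]1(C)C=O.C#C[C@H]1CC(=O)CC[C@@]1(C)C=O
F3 | step 3 | racemic cis-2-ethynyl-1-methyl-4-oxocyclohexane-1-carboxylic acid | C#C[C@@H]1CC(=O)CC[C@]1(C)C(=O)O.C#C[C@H]1CC(=O)CC[C@@]1(C)C(=O)O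
F4 | step 3 | 1-phenylethylammonium (1S,2S)-2-ethynyl-1-methyl-4-oxocyclohexane-1-carboxylate (hand of the amine not drawn) | C#C[C@@H]1CC(=O)CC[C@]1(C)C(=O)[O-].CC([NH3+])c1ccccc1
F5 | step 6 | (3E,3aR,7aS)-3-(iodomethylidene)-7a-methylhexahydro-2-benzofuran-1,5-dione | I/C=C1/OC(=O)[C@@]2(C)CCC(=O)C[C@@H]12
F6 | step 6 | 4-isopropyl-3,5-dimethoxy-2-(4,4,5,5-tetramethyl-1,3,2-dioxaborolan-2-yl)benzaldehyde | COc1cc(C=O)c(B2OC(C)(C)C(C)(C)O2)c(OC)c1C(C)C
F7 | step 7 | (1R,4S,5R)-1-hydroxy-12,14-dimethoxyicetexa-6,8,10(20),11,13-pentaen-19,6-olide | CC(C)c1c(OC)cc2c(c1OC)C=C1OC(=O)[C@@]3(C)CC[C@@H](O)C(=C2)[C@@H]13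
F8 | step 7 | (1R,4S,5R)-1-hydroxy-12-methoxy-11,14-dioxoicetexa-6,8,10(20),12-tetraen-19,6-olide | CC(C)C1=C(OC)C(=O)C2=C(C=C3OC(=O)[C@@]4(C)CC[C@@H](O)C(=C2)[C@@H]34)C1=O
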